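**Compound numbers used throughout:** 1 and 2 are the starting materials, 5 and 6 the side-chain enones, 7 methylmagnesium bromide, 10 the product of the key step, 12, 14 and 15 the ring A and ring B adjustments, 17 and 19 the isopropylidene ketone stage, 20–23 the diol and ester stages, and 24 the target. Compounds 3, 4, 8, 9, 11, 13, 16 and 18 form in the flask and are not isolated.

## The problem

The target, 3β-angeloyloxy-4α-acetoxyeudesm-7(11)-en-8-one (24), is a trans-fused decalin. With eudesmane numbering, ring A is C1–C2–C3–C4–C5–C10 and ring B is C5–C6–C7–C8–C9–C10; C10 carries the axial β-methyl, C5 an α-hydrogen, C4 an axial β-methyl and an equatorial α-acetoxy group, C3 an equatorial β-angelate, and C8 is a ketone conjugated with the exocyclic C7=C11 isopropylidene group, the four stereocentres being 3S,4S,5R,10R. C10 is an all-carbon quaternary centre with no neighbouring heteroatom, so it must be set by catalyst-controlled C–C bond formation; once set it can govern the rest: C5 by equilibration next to a C4 carbonyl, C4 by attack on a C3=C4 alkene anti to the syn-axial C10 methyl, and C3 by axial hydride delivery to a C3 ketone. The C3 and C4 oxygens are trans-diequatorial, which neither a syn-dihydroxylation (3α,4α) nor a diaxial epoxide opening (3α,4β) gives directly, so one centre has to be corrected afterwards. The sensitive parts are the angelate, which drifts to the tiglate under acid, base, heat or nucleophilic catalysis; the hindered tertiary acetate, which is hard to install and can eliminate or exchange with its neighbour; and the α-isopropylidene ketone, which can deconjugate or undergo retro-aldol cleavage. All three argue for esterification at the very end and against enolate chemistry after it. C4 and C8 are both carbonyl carbons at some stage and must be told apart. The enabling feature is the 1,3-relationship C4–C5–C10: a ring A enone with its carbonyl at C4 and its alkene at C5=C10 accepts the angular methyl at C10 and thereby forms its enolate at C5, the carbon that must bond to C6, so a C10 side chain C9–C8–C7–C6 ending in a leaving group turns one conjugate addition into the whole bicycle.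

## Retrosynthesis

**Ester bonds (24 ⇒ 23 ⇒ 22).** The acetyl C–O bond at C4 and then the angeloyl C–O bond at C3 are cut, leading through mono-ester 23 to diol 22. This keeps the isomerisable angelate and the tertiary acetate out of every earlier step. Carrying an ester through the C3 redox correction would instead invite 1,2-acyl migration between O3 and O4. The forward reactions must distinguish a secondary equatorial hydroxyl from a tertiary one and must acylate without Z-to-E isomerisation.

**C3 and C4 oxygens (22 ⇒ 21 ⇒ 20 ⇒ 19).** Both C–O bonds are traced to the C3=C4 alkene of dienone 19. Syn-dihydroxylation from the α-face gives 20 with C4 correct and C3 wrong; oxidation to ketol 21 and axial hydride delivery then correct C3. An epoxide route is rejected because trans-diaxial opening of a 3α,4α-epoxide would give the 3α,4β-diol. Precursor 19 has two fewer stereocentres and no hydroxyls. The forward steps need face selectivity from the C10 methyl and reagents that leave the C7=C11 enone alone.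

**Isopropylidene (19 ⇒ 17 ⇒ 15).** The C7–C11 bond is cut as an aldol addition of C8 ketone 15, through its enolate 16, to the simplest dialkyl ketone, which supplies C11 and its two methyls. This gives 17, and dehydration through mesylate 18 leads to 19. Placing this before ring A oxidation means C8 is the only enolisable ketone present and no ester or ketol meets a strong base. It also makes a C8 protecting group unnecessary, because the hindered enone should survive steps 9–13. Forward, enolisation must go to C7 and not to the neopentyl C9, and elimination must end in the conjugated isomer.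

**C15 methyl and C8 carbonyl (15 ⇒ 14 ⇒ 12 ⇒ 10).** The C4–C15 bond is cut to enol triflate 14 (cross-coupling). The C8 carbonyl is traced to the exocyclic methylene of 12 (ozonolysis through ozonide 13), and the triflate to ketone 10 (through enolate 11). The order matters. As an enol triflate, the C4 carbonyl is hidden as an electron-poor alkene while C8 is unveiled, so a 4,8-diketone never has to be differentiated. The methyl is coupled only after ozonolysis, so no electron-rich trisubstituted alkene competes for ozone. What remains, 10, has two stereocentres and one alkene.

**Ring B and the angular methyl (10 ⇒ 6 + 7).** The C10–CH3 and C5–C6 bonds are cut together. A Robinson annulation would also deliver the angular methyl, but it places the ring B carbonyl at C9, next to the quaternary carbon, so a 1,2-carbonyl transposition to C8 would be owed. Here the quaternary centre, ring B and the ring fusion come from one operation on the achiral monocyclic enone 6 and methylmagnesium bromide (7), and the C8 carbon arrives as a masked ketone in the right place. The forward reaction must be enantioselective at C10, must convert enolate 8 into the C5–C6 bond before it is protonated, and must end trans-fused, which equilibration of cis epimer 9 should secure.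

**Side chain (6 ⇒ 5 ⇒ 1 + 2).** The C–Cl bond goes back to alcohol 5. The C9–C10 bond is cut between the enone β-carbon and an allyl nucleophile: dianion 3 of 3-methylbut-3-en-1-ol (1) adds 1,2 to 3-ethoxycyclohex-2-en-1-one (2), and acid converts carbinolate 4 into the transposed enone. Both starting materials are commodity chemicals, and 1 supplies the C8 methylene and the C6 oxygen. Nothing stereochemical is at stake; the forward steps only have to keep the skipped diene out of conjugation.

## Roads not taken

**Alternative 1:** The cut is transannular. The C5–C10 bond and the C4–O bond are removed together, which unfolds both rings into the ten-membered triene (3S,1(10)E,4E)-3-(tert-butyldimethylsilyloxy)germacra-1(10),4,7(11)-trien-8-one A1. In the forward direction dilute aqueous acid would protonate C1 of A1, C5 of the C4=C5 alkene would bond to the C10 cation across the ring, and water would quench the C4 cation. The product of this key step would be 3β-(tert-butyldimethylsilyloxy)-4α-hydroxyeudesm-7(11)-en-8-one A2. Compound A2 already holds every skeletal carbon, the isopropylidene ketone and both oxygens, and acetylation, desilylation and angeloylation would take A2 to 24 in three steps. The merit is plain: one step makes both rings and C4, C5 and C10, and from A1 this road is far shorter than the thirteen steps chosen here. The weak points lie in A1 itself. A1 is a conformationally mobile medium ring whose only stereocentre, C3, must be installed enantioselectively and must then decide which face of the diene reacts. The C4 cation on the way to A2 can lose a proton to three different alkenes as easily as it captures water. E,E-cyclodeca-1,5-dienes of the A1 type are also prone to Cope rearrangement on warming and to alkene migration in acid. In comparison the chosen plan is longer, but it sets C10 with a catalyst on a simple enone, fixes C5, C4 and C3 by substrate control in a rigid trans-decalin, and does not depend on how a cation partitions between hydration and elimination.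

**Alternative 2:** Only the C9–C10 bond is cut, and ring A is taken back to an arene, the phenol methyl 4-(3-hydroxy-2,6-dimethylphenyl)-2-methylidenebutyl carbonate A3. Pd2(dba)3 (zerovalent palladium) with a chiral diphosphine would ionise the allylic carbonate of A3, and the phenolate would attack the π-allyl through its para carbon C10. This would give the cross-conjugated dienone (4aS)-1,4a-dimethyl-6-methylidene-5,6,7,8-tetrahydronaphthalen-2(4aH)-one A4, with the quaternary centre set by the ligand. Dienone A4 shares ring B and the C8 methylene with 10. It is better than the chosen plan in one respect: the C15 methyl and the C3 oxygen are present from the start, so steps 4 and 6 would disappear. The weak points are these. The tether of A3 lies between an ortho and a para carbon that both bear a methyl and both close a six-membered ring, so ortho/para and C/O selectivity are not secured by the substrate. A3 is a 1,2,3,4-tetrasubstituted arene needing its own multistep synthesis. A4 arrives with C5 sp2 and two ring A alkenes too many, so the trans fusion would have to come from a reduction and the C4 oxygen from a separate enolate oxidation, which returns the steps saved. Against the shorter ring A sequence from A4, the chosen plan sets C5 by equilibration and both oxygens by one dihydroxylation.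

**Alternative 3:** Two bonds are cut, C4–C5 and C9–C10, which opens both rings to the acyclic enyne tert-butyldimethyl{[(5E)-6-methyl-3-(propan-2-ylidene)undeca-1,5-dien-9-yn-2-yl]oxy}silane A5. A chiral monovalent gold complex, for example DTBM-SEGPHOS(AuCl)2 of the handedness required for 10R, activated with AgSbF6, would activate the methyl-substituted alkyne of A5. C5 of the E-alkene would attack C4 in a 6-endo-dig closure, and C9 of the silyl dienol ether would trap the C10 cation, giving eudesma-3,7(11)-dien-8-one A6. Dienone A6 is the same compound as 19, so the two plans share steps 9–13. This road would make both rings, the trans fusion (anti addition across the E-alkene), the C3=C4 alkene and the enone in one step from an open chain. In convergence and in the absence of masking and redox steps it is clearly superior to steps 3–8 of the chosen plan. Its weak points are that enantioselective gold-initiated polyene cyclisations are best established for terminal alkynes and for heteroatom or arene terminators. The internal alkyne of A5 is less reactive and blurs the endo/exo choice, and a cross-conjugated 2-silyloxydiene is an acid-labile terminator. A5 also needs a geometrically pure trisubstituted alkene and a regioselectively formed dienol ether, so its synthesis would not be much shorter than the eight steps to 19. What the chosen plan sets against the single step to A6 is the reliability of its individual events: the quaternary centre is made on a ring, where catalyst control is best documented, and the ring fusion is corrected thermodynamically instead of resting on one concerted transition state.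

Key step: step 3

Assumption: the antipode of the chiral NHC ligand that delivers methyl to the enone face leading to 10R is meant throughout; its sense of induction is assigned by analogy with simple 3-alkylcyclohex-2-enones and has to be confirmed on 6.

## Route

Step 1
Reactants: 1 3-methylbut-3-en-1-ol; 2 3-ethoxycyclohex-2-en-1-one
Product: 5 3-(4-hydroxy-2-methylidenebutyl)cyclohex-2-en-1-one, via dilithio dianion 3 (not isolated), via dilithium carbinolate 4 (not isolated)
Conditions: 1, n-BuLi (2.1 equiv), TMEDA, Et2O/hexane, 0 °C → rt; 2, THF, −78 → 0 °C; then 1 M HCl, 0 °C, short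
Reagents that add atoms: water, O
Why: Allylic lithiation of the alkoxide of 1 gives a dianion with two equivalent CH2 termini, so its 1,2-addition to the vinylogous ester 2 has no regiochemical ambiguity; dilute acid then effects the Stork–Danheiser transposition (loss of the tertiary hydroxyl, hydrolysis of the enol ether) to the 3-substituted enone. Brief, cold acid treatment should keep the skipped diene out of conjugation.

Step 2
Reactants: 5 3-(4-hydroxy-2-methylidenebutyl)cyclohex-2-en-1-one
Product: 6 3-(4-chloro-2-methylidenebutyl)cyclohex-2-en-1-one
Conditions: PPh3, CCl4, CH2Cl2, 0 °C → rt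
Reagents that add atoms: tetrachloromethane, ClC(Cl)(Cl)Cl
Why: Appel reaction: chloride displaces the alkoxyphosphonium ion of the primary alcohol by SN2 under essentially neutral conditions, which spares the enone and the doubly allylic C9 methylene.

Step 3
Reactants: 6 3-(4-chloro-2-methylidenebutyl)cyclohex-2-en-1-one; 7 methylmagnesium bromide
Product: 10 (4aR,8aR)-4a-methyl-6-methylideneoctahydronaphthalen-1(2H)-one, via bromomagnesium enolate 8 (not isolated), via cis-fused C5 epimer 9 (not isolated)
Conditions: Cu(OTf)2 (3 mol %), chiral N-mesityl-N′-(1-hydroxy-4-methylpentan-2-yl)imidazolinium hexafluorophosphate (NHC precursor, 4 mol %), MeMgBr (1.15 equiv, slow addition), Et2O, −30 → 0 °C; then THF, DMPU, LiI, 40 °C; then NaOMe, MeOH, rt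
Reagents that add atoms: methylmagnesium bromide (7), C[Mg]Br
Why: MeMgBr reduces Cu(OTf)2 (divalent copper) to a monovalent copper–NHC methyl complex, which binds the enone of 6 as a π-complex and transfers methyl to C10 through a trivalent copper intermediate and reductive elimination, leaving the C4–C5 bromomagnesium enolate 8 with defined regiochemistry. The closest known reaction type is the copper-catalysed asymmetric conjugate addition of Grignard reagents to 3-substituted cyclohex-2-enones, combined with Michael-initiated ring closure in which the enolate displaces a tethered chloride. Ring B closes by 6-exo-tet C-alkylation of C5 on C6 once DMPU loosens the magnesium enolate and iodide exchanges the chloride; O-alkylation would need an eight-membered ring and is not expected. C10 is set by the chiral NHC on copper, which selects the enone face, and as a quaternary centre it cannot epimerise afterwards. C5 is probably formed mainly cis (the chain reaches the enolate carbon from an equatorial position) and is then equilibrated by NaOMe through the C4 enolate to the trans-fused ketone 10, expected to be the more stable isomer because the axial C10 methyl loses two of its four syn-axial hydrogens to the sp2 carbons C4 and C8. The step needs 1,4- over 1,2-addition (copper catalysis and slow Grignard addition), no coupling of MeMgBr with the halide (a primary chloride is inert to the organocopper species in Et2O at −30 to 0 °C, and iodide is added only after the Grignard reagent is consumed) and no deprotonation at the doubly allylic C9 (low temperature, fast catalysed addition).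

Step 4
Reactants: 10 (4aR,8aR)-4a-methyl-6-methylideneoctahydronaphthalen-1(2H)-one
Product: 12 (4aR,8aR)-4a-methyl-6-methylidene-3,4,4a,5,6,7,8,8a-octahydronaphthalen-1-yl trifluoromethanesulfonate, via lithium enolate 11 (not isolated)
Conditions: LiN(iPr)2, THF, −78 °C; PhNTf2, −78 → 0 °C
Reagents that add atoms: N-phenylbis(trifluoromethanesulfonimide), O=S(=O)(N(c1ccccc1)S(=O)(=O)C(F)(F)F)C(F)(F)F
Why: Kinetic deprotonation by the hindered amide occurs at the C3 methylene and not at the tertiary C5–H next to the quaternary centre, and O-sulfonylation of the enolate gives the C3=C4 enol triflate with C5 and C10 untouched. The triflate also masks the C4 carbonyl as an electron-poor alkene for step 5.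

Step 5
Reactants: 12 (4aR,8aR)-4a-methyl-6-methylidene-3,4,4a,5,6,7,8,8a-octahydronaphthalen-1-yl trifluoromethanesulfonate
Product: 14 (4aR,8aR)-4a-methyl-6-oxo-3,4,4a,5,6,7,8,8a-octahydronaphthalen-1-yl trifluoromethanesulfonate, via spiro ozonide 13 (not isolated)
Conditions: O3, CH2Cl2, −78 °C (Sudan Red 7B end point); PPh3, −78 °C → rt
Reagents that add atoms: ozone, [O-][O+]=O
Why: Ozonolysis: the electrophilic oxidant attacks the electron-rich 1,1-disubstituted C8 methylene much faster than the triflate-bearing C3=C4 bond, and Criegee fragmentation followed by reduction of the ozonide reveals the C8 ketone. The indicator dye marks the end point before the second alkene is touched.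

Step 6
Reactants: 14 (4aR,8aR)-4a-methyl-6-oxo-3,4,4a,5,6,7,8,8a-octahydronaphthalen-1-yl trifluoromethanesulfonate
Product: 15 (4aR,8aR)-5,8a-dimethyl-3,4,4a,7,8,8a-hexahydronaphthalen-2(1H)-one
Conditions: MeZnCl, Pd(PPh3)4 (5 mol %), THF, rt → 50 °C
Reagents that add atoms: methylzinc chloride, C[Zn]Cl
Why: Negishi coupling: oxidative addition of zerovalent palladium into the C4–OTf bond, transmetalation from zinc and reductive elimination place the C15 methyl on C4 and keep the alkene at C3=C4. The organozinc reagent does not add to the C8 ketone, and a methyl group offers no β-hydride pathway.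

Step 7
Reactants: 15 (4aR,8aR)-5,8a-dimethyl-3,4,4a,7,8,8a-hexahydronaphthalen-2(1H)-one
Product: 17 (4aR,8aR)-3-(2-hydroxypropan-2-yl)-5,8a-dimethyl-3,4,4a,7,8,8a-hexahydronaphthalen-2(1H)-one (C7 epimers), via lithium enolate 16 (not isolated)
Conditions: LiN(iPr)2, THF, −78 °C; acetone, −78 °C; aq NH4Cl at −78 °C
Reagents that add atoms: acetone, CC(C)=O
Why: Aldol addition: the amide base removes a proton from C7 and not from C9, which is neopentyl next to the quaternary C10, and the lithium enolate adds to acetone; quenching cold prevents retro-aldol cleavage. The new C7 centre is of no consequence because it becomes sp2 in step 8.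

Step 8
Reactants: 17 (4aR,8aR)-3-(2-hydroxypropan-2-yl)-5,8a-dimethyl-3,4,4a,7,8,8a-hexahydronaphthalen-2(1H)-one
Product: 19 (5R,10R)-eudesma-3,7(11)-dien-8-one, via tertiary mesylate 18 (not isolated)
Conditions: MsCl, Et3N, CH2Cl2, 0 °C; then DBU, rt
Reagents that add atoms: none
Why: Mesylation of the tertiary alcohol followed by DBU gives E1cB elimination through the C7 enolate, which can only produce the conjugated C7=C11 isopropylidene ketone. Any isopropenyl isomer formed by competing E1 loss should be drawn into conjugation by the same base.

Step 9
Reactants: 19 (5R,10R)-eudesma-3,7(11)-dien-8-one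
Product: 20 3α,4α-dihydroxyeudesm-7(11)-en-8-one
Conditions: OsO4 (2 mol %), NMO, acetone/H2O, rt
Reagents that add atoms: osmium tetroxide, O=[Os](=O)(=O)=O (transfers both oxygen atoms); N-methylmorpholine N-oxide, C[N+]1([O-])CCOCC1, and water, O (replenish the oxygen on osmium)
Why: Upjohn dihydroxylation: OsO4 adds in a concerted [3+2] manner to the electron-rich trisubstituted C3=C4 alkene and not to the electron-poor tetrasubstituted C7=C11 enone. The axial C10 methyl is syn-axial to the β-face of C4, so both oxygens arrive from the α-face; this sets C4 (4α-OH, 4β-Me) correctly and C3 provisionally as 3α.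

Step 10
Reactants: 20 3α,4α-dihydroxyeudesm-7(11)-en-8-one
Product: 21 4α-hydroxyeudesm-7(11)-ene-3,8-dione
Conditions: IBX, DMSO, rt
Reagents that add atoms: none
Why: IBX oxidises the secondary axial C3 alcohol to the ketone and, unlike NaIO4 or Pb(OAc)4, does not cleave the glycol C–C bond; the tertiary C4 hydroxyl cannot be oxidised and the enone is inert at room temperature.

Step 11
Reactants: 21 4α-hydroxyeudesm-7(11)-ene-3,8-dione
Product: 22 3β,4α-dihydroxyeudesm-7(11)-en-8-one
Conditions: NaBH4, MeOH/CH2Cl2 (1:1), −78 °C
Reagents that add atoms: none
Why: At −78 °C borohydride should reduce the saturated, α-oxygenated C3 ketone much faster than the hindered, conjugated C8 enone. Hydride enters along the axial α trajectory because the axial 4β-methyl blocks the β-face, giving the equatorial 3β-alcohol and thus the trans-diequatorial diol.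

Step 12
Reactants: 22 3β,4α-dihydroxyeudesm-7(11)-en-8-one
Product: 23 3β-angeloyloxy-4α-hydroxyeudesm-7(11)-en-8-one
Conditions: angelic acid, 2,4,6-trichlorobenzoyl chloride, Et3N, toluene, rt; then 22, 80 °C
Reagents that add atoms: angelic acid [(Z)-2-methylbut-2-enoic acid], C/C=C(/C)C(=O)O
Why: Yamaguchi-type esterification: the alcohol attacks the less hindered angeloyl carbonyl of the mixed anhydride, and only the secondary C3 hydroxyl reacts, the tertiary C4 hydroxyl being too hindered. Omitting a nucleophilic pyridine catalyst avoids the addition–elimination pathway by which activated angeloyl species turn into tigloyl ones.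

Step 13
Reactants: 23 3β-angeloyloxy-4α-hydroxyeudesm-7(11)-en-8-one
Product: 24 3β-angeloyloxy-4α-acetoxyeudesm-7(11)-en-8-one (target, CNP0141494.1)
Conditions: Ac2O, DMAP, Et3N, CH2Cl2, 40 °C
Reagents that add atoms: acetic anhydride, CC(=O)OC(C)=O
Why: DMAP-catalysed acylation through the N-acetylpyridinium ion is the standard way to esterify a hindered tertiary alcohol. No stereocentre is touched, and the finished angelate ester, unlike an activated angeloyl derivative, should keep its Z geometry under these mildly basic conditions.

## Compound list

1 | 3-methylbut-3-en-1-ol | C=C(C)CCO | starting material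
2 | 3-ethoxycyclohex-2-en-1-one | CCOC1=CC(=O)CCC1 | starting material
3 | dilithio dianion of 1 [lithium 3-(lithiomethyl)but-3-en-1-olate] | [Li]CC(=C)CCO[Li] | intermediate (not isolated)
4 | dilithium alkoxide of 3-ethoxy-1-(4-hydroxy-2-methylidenebutyl)cyclohex-2-en-1-ol (racemic) | CCOC1=CC(O[Li])(CC(=C)CCO[Li])CCC1 | intermediate (not isolated)
5 | 3-(4-hydroxy-2-methylidenebutyl)cyclohex-2-en-1-one | O=C1C=C(CC(=C)CCO)CCC1 | intermediate
6 | 3-(4-chloro-2-methylidenebutyl)cyclohex-2-en-1-one | O=C1C=C(CC(=C)CCCl)CCC1 | intermediate
7 | methylmagnesium bromide | C[Mg]Br | starting material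
8 | bromomagnesium C4–C5 enolate of (R)-3-(4-chloro-2-methylidenebutyl)-3-methylcyclohexanone | Br[Mg]OC1=C[C@@](C)(CC(=C)CCCl)CCC1 | intermediate (not isolated)
9 | (4aR,8aS)-4a-methyl-6-methylideneoctahydronaphthalen-1(2H)-one (cis-fused; 5S,10R in eudesmane numbering) | O=C1CCC[C@]2(C)CC(=C)CC[C@H]12 | intermediate (not isolated)
10 | (4aR,8aR)-4a-methyl-6-methylideneoctahydronaphthalen-1(2H)-one (trans-fused; 5R,10R) | O=C1CCC[C@]2(C)CC(=C)CC[C@@H]12 | intermediate
11 | lithium C3–C4 enolate of 10 | [Li]OC1=CCC[C@]2(C)CC(=C)CC[C@@H]12 | intermediate (not isolated)
12 | (4aR,8aR)-4a-methyl-6-methylidene-3,4,4a,5,6,7,8,8a-octahydronaphthalen-1-yl trifluoromethanesulfonate | O=S(=O)(OC1=CCC[C@]2(C)CC(=C)CC[C@@H]12)C(F)(F)F | intermediate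
13 | spiro 1,2,4-trioxolane (ozonide) at C8 of 12, mixture at the spiro carbon | O=S(=O)(OC1=CCC[C@]2(C)CC3(CC[C@@H]12)OCOO3)C(F)(F)F | intermediate (not isolated)
14 | (4aR,8aR)-4a-methyl-6-oxo-3,4,4a,5,6,7,8,8a-octahydronaphthalen-1-yl trifluoromethanesulfonate | O=S(=O)(OC1=CCC[C@]2(C)CC(=O)CC[C@@H]12)C(F)(F)F | intermediate
15 | (4aR,8aR)-5,8a-dimethyl-3,4,4a,7,8,8a-hexahydronaphthalen-2(1H)-one | CC1=CCC[C@]2(C)CC(=O)CC[C@@H]12 | intermediate
16 | lithium C7–C8 enolate of 15 | CC1=CCC[C@]2(C)CC(O[Li])=CC[C@@H]12 | intermediate (not isolated)
17 | (4aR,8aR)-3-(2-hydroxypropan-2-yl)-5,8a-dimethyl-3,4,4a,7,8,8a-hexahydronaphthalen-2(1H)-one, C7 epimers | CC1=CCC[C@]2(C)CC(=O)C(C(C)(C)O)C[C@@H]12 | intermediate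
18 | methanesulfonate of the tertiary alcohol of 17 | CC1=CCC[C@]2(C)CC(=O)C(C(C)(C)OS(C)(=O)=O)C[C@@H]12 | intermediate (not isolated)
19 | (5R,10R)-eudesma-3,7(11)-dien-8-one | CC1=CCC[C@]2(C)CC(=O)C(=C(C)C)C[C@@H]12 | intermediate
20 | 3α,4α-dihydroxyeudesm-7(11)-en-8-one (3R,4S,5R,10R) | O[C@@H]1CC[C@]2(C)CC(=O)C(=C(C)C)C[C@H]2[C@]1(C)O | intermediate
21 | 4α-hydroxyeudesm-7(11)-ene-3,8-dione (4S,5R,10R) | O=C1CC[C@]2(C)CC(=O)C(=C(C)C)C[C@H]2[C@]1(C)O | intermediate
22 | 3β,4α-dihydroxyeudesm-7(11)-en-8-one (3S,4S,5R,10R) | O[C@H]1CC[C@]2(C)CC(=O)C(=C(C)C)C[C@H]2[C@]1(C)O | intermediate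
23 | 3β-angeloyloxy-4α-hydroxyeudesm-7(11)-en-8-one | C/C=C(/C)C(=O)O[C@H]1CC[C@]2(C)CC(=O)C(=C(C)C)C[C@H]2[C@]1(C)O | intermediate
24 | 3β-angeloyloxy-4α-acetoxyeudesm-7(11)-en-8-one (3S,4S,5R,10R) | C/C=C(/C)C(=O)O[C@H]1CC[C@]2(C)CC(=O)C(=C(C)C)C[C@H]2[C@]1(C)OC(C)=O | target

## Step count and risk

Total step count: 13. Longest linear sequence: 13 steps (the route is linear from 1 and 2).

**Step 3 (key step).**
- *What may go wrong:* facial discrimination in the methyl transfer may be lower than with larger Grignard reagents. The Grignard reagent may abstract a proton at the doubly allylic C9 instead of adding. Alkylation of the magnesium enolate may be slow, so that it is protonated or the halide couples with residual Grignard reagent. The equilibration may stop short of the trans isomer.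
- *Fallback:* from 6, conjugate addition of AlMe3 catalysed by copper thiophene-2-carboxylate (CuO2C–C4H3S, monovalent copper) and a chiral phosphoramidite in Et2O, followed by aqueous work-up, should give the open chloro ketone (R)-3-(4-chloro-2-methylidenebutyl)-3-methylcyclohexan-1-one F1. This is cyclised separately with KOtBu and catalytic NaI in tBuOH/THF. Under these conditions the enolates equilibrate, only the C5 enolate can close a six-membered ring, and the same base epimerises C5, so the sequence returns to the route at 10.

**Step 5.**
- *What may go wrong:* over-oxidation, with ozone also attacking the enol triflate alkene once the methylene is consumed, and loss of the triflate during reductive work-up.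
- *Fallback:* from 12, OsO4-catalysed dihydroxylation (NMO) of the methylene, which discriminates still more strongly against the triflate-bearing alkene, gives the glycol (4aR,8aR)-6-hydroxy-6-(hydroxymethyl)-4a-methyl-3,4,4a,5,6,7,8,8a-octahydronaphthalen-1-yl trifluoromethanesulfonate F2 (C8 epimers). Cleavage with NaIO4 returns to the route at 14.

**Step 7.**
- *What may go wrong:* competing enolisation toward C9, proton transfer from acetone to the enolate, and retro-aldol cleavage during work-up.
- *Fallback:* from 15, the enolate is trapped with Me3SiCl to give the C7=C8 trimethylsilyl enol ether of 15 F3, from which a minor C8=C9 regioisomer can be removed. A TiCl4-mediated Mukaiyama addition to acetone in CH2Cl2 at −78 °C then proceeds under non-basic conditions and returns to the route at 17.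

**Step 11.**
- *What may go wrong:* partial reduction of the C8 enone carbonyl, or hydride delivery from the β-face, which would regenerate the 3α-alcohol.
- *Fallback:* from 21, both carbonyls are reduced deliberately with NaBH4/CeCl3 to the triol 3β,4α,8-trihydroxyeudesm-7(11)-ene F4 (C8 epimers). MnO2, which oxidises only the allylic alcohol, then restores the C8 enone and returns to the route at 22.

**Step 12.**
- *What may go wrong:* Z-to-E isomerisation of the activated angeloyl unit, and slow acylation of the secondary hydroxyl next to the fully substituted C4.
- *Fallback:* from 22, the C3 hydroxyl is esterified (carbodiimide, DMAP) with 2-[bis(2,2,2-trifluoroethoxy)phosphoryl]propanoic acid to give the phosphonate ester 3β-{2-[bis(2,2,2-trifluoroethoxy)phosphoryl]propanoyloxy}-4α-hydroxyeudesm-7(11)-en-8-one F5. A Still–Gennari olefination with acetaldehyde (KN(SiMe3)2, 18-crown-6, THF, −78 °C) then builds the Z-trisubstituted alkene on the substrate and returns to the route at 23.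

**Step 13.**
- *What may go wrong:* incomplete acylation of the hindered tertiary hydroxyl, elimination of the tertiary oxygen, and migration of the angeloyl group from O3 to O4 followed by acetylation at O3.
- *Fallback:* from 21, the tertiary hydroxyl is acetylated before C3 is reduced (Ac2O, DMAP), giving 4α-acetoxyeudesm-7(11)-ene-3,8-dione F6. NaBH4 in MeOH/CH2Cl2 at −78 °C, as in step 11, then gives 4α-acetoxy-3β-hydroxyeudesm-7(11)-en-8-one F7, which is angeloylated at once under the conditions of step 12 to limit acetyl migration and returns to the route at 24.

## Further compounds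

F1 | step 3 | (R)-3-(4-chloro-2-methylidenebutyl)-3-methylcyclohexan-1-one | O=C1CCC[C@](C)(CC(=C)CCCl)C1
F2 | step 5 | (4aR,8aR)-6-hydroxy-6-(hydroxymethyl)-4a-methyl-3,4,4a,5,6,7,8,8a-octahydronaphthalen-1-yl trifluoromethanesulfonate (C8 epimers) | O=S(=O)(OC1=CCC[C@]2(C)CC(O)(CO)CC[C@@H]12)C(F)(F)F
F3 | step 7 | C7=C8 trimethylsilyl enol ether of 15 | CC1=CCC[C@]2(C)CC(O[Si](C)(C)C)=CC[C@@H]12
F4 | step 11 | 3β,4α,8-trihydroxyeudesm-7(11)-ene (C8 epimers) | O[C@H]1CC[C@]2(C)CC(O)C(=C(C)C)C[C@H]2[C@]1(C)O
F5 | step 12 | 3β-{2-[bis(2,2,2-trifluoroethoxy)phosphoryl]propanoyloxy}-4α-hydroxyeudesm-7(11)-en-8-one | CC(C(=O)O[C@H]1CC[C@]2(C)CC(=O)C(=C(C)C)C[C@H]2[C@]1(C)O)P(=O)(OCC(F)(F)F)OCC(F)(F)F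
F6 | step 13 | 4α-acetoxyeudesm-7(11)-ene-3,8-dione | O=C1CC[C@]2(C)CC(=O)C(=C(C)C)C[C@H]2[C@]1(C)OC(C)=O
F7 | step 13 | 4α-acetoxy-3β-hydroxyeudesm-7(11)-en-8-one | O[C@H]1CC[C@]2(C)CC(=O)C(=C(C)C)C[C@H]2[C@]1(C)OC(C)=O
A1 | alternative 1 | (3S,1(10)E,4E)-3-(tert-butyldimethylsilyloxy)germacra-1(10),4,7(11)-trien-8-one | C/C1=C\C[C@H](O[Si](C)(C)C(C)(C)C)/C(C)=C/CC(=C(C)C)C(=O)C1
A2 | alternative 1 | 3β-(tert-butyldimethylsilyloxy)-4α-hydroxyeudesm-7(11)-en-8-one | CC(C)(C)[Si](C)(C)O[C@H]1CC[C@]2(C)CC(=O)C(=C(C)C)C[C@H]2[C@]1(C)O
A3 | alternative 2 | methyl 4-(3-hydroxy-2,6-dimethylphenyl)-2-methylidenebutyl carbonate | Cc1ccc(O)c(C)c1CCC(=C)COC(=O)OC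
A4 | alternative 2 | (4aS)-1,4a-dimethyl-6-methylidene-5,6,7,8-tetrahydronaphthalen-2(4aH)-one | CC1=C2CCC(=C)C[C@@]2(C)C=CC1=O
A5 | alternative 3 | tert-butyldimethyl{[(5E)-6-methyl-3-(propan-2-ylidene)undeca-1,5-dien-9-yn-2-yl]oxy}silane | CC#CCC/C(C)=C/CC(=C(C)C)C(=C)O[Si](C)(C)C(C)(C)C
A6 | alternative 3 | eudesma-3,7(11)-dien-8-one (identical with 19) | CC1=CCC[C@]2(C)CC(=O)C(=C(C)C)C[C@@H]12
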